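**Retrosynthetic overview**
1. Target 12 ⇒ acetonide 11 (acid hydrolysis last); the coumarin O7–C1 ether ⇒ Mitsunobu of allylic alcohol 9 with purchased 5,7-dihydroxycoumarin 10.
2. Key disconnection C8–C9 ⇒ allyl ester 7: visible-light palladium/iridium decarboxylative allylation, with C9 set trans to the tartrate-derived C10.
3. Ester 7 ⇒ allylic alcohol 2 (geranyl acetate, SeO2; fixes 6E) + hydroxy acid 6 (D-tartrate acetonide diester: half-saponification, MeMgBr).
4. Rings: none is built; the coumarin bicycle is bought intact, and the dioxolane arrives with the tartrate acetonide and is removed last.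

Assumption: geranyl acetate, (+)-dimethyl 2,3-O-isopropylidene-D-tartrate and 5,7-dihydroxycoumarin are bought as such. Side-chain carbons are numbered C1–C12 from the ether oxygen.

**Step 1**
Reactants: 1 geranyl acetate, (2E)-3,7-dimethylocta-2,6-dien-1-yl acetate
Product: 2 (2E,6E)-8-hydroxy-3,7-dimethylocta-2,6-dien-1-yl acetate
Conditions: SeO2 (0.1 equiv), t-BuOOH (70% aq., 3 equiv), salicylic acid (0.1 equiv), CH2Cl2, rt
Reagents that add atoms: tert-butyl hydroperoxide (net oxygen source, relayed by the SeO2 catalyst), CC(C)(C)OO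
Why: Catalytic SeO2/t-BuOOH allylic oxidation (ene reaction, then [2,3]-sigmatropic shift) hydroxylates the E-methyl of the electron-rich 6,7-olefin and leaves the acetate-deactivated 2,3-olefin alone, fixing the 6E geometry.

**Step 2**
Reactants: 3 dimethyl (4S,5S)-2,2-dimethyl-1,3-dioxolane-4,5-dicarboxylate
Product: 4 (4S,5S)-5-(methoxycarbonyl)-2,2-dimethyl-1,3-dioxolane-4-carboxylic acid
Conditions: KOH (1.0 equiv), MeOH, 0 °C to rt; then 1 M HCl to pH 2–3, 0 °C
Reagents that add atoms: potassium hydroxide (carboxyl OH oxygen), [K+].[OH-]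
Why: Mono-saponification of a C2-symmetric diester; the two esters are equivalent and the first carboxylate retards the second hydrolysis, so one half-ester forms with both stereocentres untouched.

**Step 3**
Reactants: 4 (4S,5S)-5-(methoxycarbonyl)-2,2-dimethyl-1,3-dioxolane-4-carboxylic acid
Product: 6 (4S,5S)-5-(2-hydroxypropan-2-yl)-2,2-dimethyl-1,3-dioxolane-4-carboxylic acid, via acetyl carboxylate 5 (not isolated)
Conditions: MeMgBr (4 equiv), THF, −20 °C to rt; sat. NH4Cl, then 1 M HCl to pH 3, 0 °C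
Reagents that add atoms: methylmagnesium bromide (two methyl groups), C[Mg]Br
Why: Grignard double addition; the first equivalent only forms an unreactive magnesium carboxylate, the next two take the ester through the ketone to the tertiary carbinol, and the adjacent purchased S centre (future C10) is not enolised.

**Step 4**
Reactants: 2 (2E,6E)-8-hydroxy-3,7-dimethylocta-2,6-dien-1-yl acetate; 6 (4S,5S)-5-(2-hydroxypropan-2-yl)-2,2-dimethyl-1,3-dioxolane-4-carboxylic acid
Product: 7 (2E,6E)-8-(acetyloxy)-2,6-dimethylocta-2,6-dien-1-yl (4S,5S)-5-(2-hydroxypropan-2-yl)-2,2-dimethyl-1,3-dioxolane-4-carboxylate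
Conditions: EDC·HCl (1.3 equiv), DMAP (0.1 equiv), CH2Cl2, 0 °C to rt
Reagents that add atoms: none
Why: Steglich esterification; the primary allylic alcohol is acylated far faster than the tertiary hydroxyl, and self-lactonisation would need a strained trans-fused bicycle.

**Step 5**
Reactants: 7 (2E,6E)-8-(acetyloxy)-2,6-dimethylocta-2,6-dien-1-yl (4S,5S)-5-(2-hydroxypropan-2-yl)-2,2-dimethyl-1,3-dioxolane-4-carboxylate
Product: 9 (2E,6E)-8-[(4R,5S)-5-(2-hydroxypropan-2-yl)-2,2-dimethyl-1,3-dioxolan-4-yl]-3,7-dimethylocta-2,6-dien-1-ol, via dienyl acetate 8 (not isolated)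
Conditions: Pd(PPh3)4 (5 mol %), [Ir(dF(CF3)ppy)2(dtbbpy)]PF6 (1 mol %), degassed MeCN (0.05 M), 450 nm LEDs, rt; then MeOH, K2CO3 (0.2 equiv), rt, one pot
Reagents that add atoms: none
Why: Proposed new method: visible-light dual palladium/iridium decarboxylative allylation of an α-alkoxy (dioxolane-4-)carboxylic allyl ester. Zerovalent palladium ionises the ester to a syn 2-methyl-π-allylpalladium carboxylate ion pair; the excited trivalent iridium photocatalyst (about +1.2 V vs SCE) oxidises the α-alkoxy carboxylate; CO2 is lost; the nucleophilic dioxolan-4-yl radical is captured at the unsubstituted CH2 terminus of the allylpalladium unit while reduced (divalent) iridium closes both cycles. This forms C8–C9 with the 6E olefin retained, and sets C9 as R by bond formation anti to the bulky 2-hydroxypropan-2-yl group on the purchased S centre (trans-dioxolane). Closest known reaction type: palladium/photoredox decarboxylative allylation of α-amino and arylacetic allyl esters, together with photoredox decarboxylative couplings of α-oxy acids. The K2CO3/MeOH transesterification in the same flask then frees the C1 alcohol.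

**Step 6**
Reactants: 9 (2E,6E)-8-[(4R,5S)-5-(2-hydroxypropan-2-yl)-2,2-dimethyl-1,3-dioxolan-4-yl]-3,7-dimethylocta-2,6-dien-1-ol; 10 5,7-dihydroxy-2H-chromen-2-one (5,7-dihydroxycoumarin)
Product: 11 5-hydroxy-7-({(2E,6E)-8-[(4R,5S)-5-(2-hydroxypropan-2-yl)-2,2-dimethyl-1,3-dioxolan-4-yl]-3,7-dimethylocta-2,6-dien-1-yl}oxy)-2H-chromen-2-one
Conditions: 10 (2 equiv), PPh3, DIAD, THF, 0 °C to rt
Reagents that add atoms: none
Why: Mitsunobu etherification (SN2 at the primary allylic carbon, 2E retained); the 7-OH, para to the ring carbon that carries the acrylate acceptor, is the more acidic and less hindered phenol (the 5-OH is peri to H-4), and excess diphenol suppresses dialkylation.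

**Step 7**
Reactants: 11 5-hydroxy-7-({(2E,6E)-8-[(4R,5S)-5-(2-hydroxypropan-2-yl)-2,2-dimethyl-1,3-dioxolan-4-yl]-3,7-dimethylocta-2,6-dien-1-yl}oxy)-2H-chromen-2-one
Product: 12 5-hydroxy-7-{[(2E,6E,9R,10S)-9,10,11-trihydroxy-3,7,11-trimethyldodeca-2,6-dien-1-yl]oxy}-2H-chromen-2-one
Conditions: AcOH/H2O (4:1), 45 °C
Reagents that add atoms: none
Why: Mild acid hydrolysis of the isopropylidene acetal; no stereocentre is involved, and the weakly basic aryl allyl ether and the lactone tolerate aqueous acetic acid.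

**Compound list**
1 | geranyl acetate, (2E)-3,7-dimethylocta-2,6-dien-1-yl acetate | C/C(=C\COC(C)=O)CCC=C(C)C | starting material
2 | (2E,6E)-8-hydroxy-3,7-dimethylocta-2,6-dien-1-yl acetate | C/C(=C\COC(C)=O)CC/C=C(\C)CO | intermediate
3 | dimethyl (4S,5S)-2,2-dimethyl-1,3-dioxolane-4,5-dicarboxylate, (+)-dimethyl 2,3-O-isopropylidene-D-tartrate | COC(=O)[C@H]1OC(C)(C)O[C@@H]1C(=O)OC | starting material
4 | (4S,5S)-5-(methoxycarbonyl)-2,2-dimethyl-1,3-dioxolane-4-carboxylic acid | OC(=O)[C@H]1OC(C)(C)O[C@@H]1C(=O)OC | intermediate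
5 | (4S,5S)-5-acetyl-2,2-dimethyl-1,3-dioxolane-4-carboxylic acid (present as its bromomagnesium carboxylate) | OC(=O)[C@H]1OC(C)(C)O[C@@H]1C(C)=O | intermediate (not isolated)
6 | (4S,5S)-5-(2-hydroxypropan-2-yl)-2,2-dimethyl-1,3-dioxolane-4-carboxylic acid | OC(=O)[C@H]1OC(C)(C)O[C@@H]1C(C)(C)O | intermediate
7 | (2E,6E)-8-(acetyloxy)-2,6-dimethylocta-2,6-dien-1-yl (4S,5S)-5-(2-hydroxypropan-2-yl)-2,2-dimethyl-1,3-dioxolane-4-carboxylate | C/C(=C\COC(C)=O)CC/C=C(\C)COC(=O)[C@H]1OC(C)(C)O[C@@H]1C(C)(C)O | intermediate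
8 | (2E,6E)-8-[(4R,5S)-5-(2-hydroxypropan-2-yl)-2,2-dimethyl-1,3-dioxolan-4-yl]-3,7-dimethylocta-2,6-dien-1-yl acetate | C/C(=C\COC(C)=O)CC/C=C(\C)C[C@H]1OC(C)(C)O[C@@H]1C(C)(C)O | intermediate (not isolated)
9 | (2E,6E)-8-[(4R,5S)-5-(2-hydroxypropan-2-yl)-2,2-dimethyl-1,3-dioxolan-4-yl]-3,7-dimethylocta-2,6-dien-1-ol | C/C(=C\CO)CC/C=C(\C)C[C@H]1OC(C)(C)O[C@@H]1C(C)(C)O | intermediate
10 | 5,7-dihydroxy-2H-chromen-2-one (5,7-dihydroxycoumarin) | Oc1cc(O)c2ccc(=O)oc2c1 | starting material
11 | 5-hydroxy-7-({(2E,6E)-8-[(4R,5S)-5-(2-hydroxypropan-2-yl)-2,2-dimethyl-1,3-dioxolan-4-yl]-3,7-dimethylocta-2,6-dien-1-yl}oxy)-2H-chromen-2-one | C/C(=C\COc1cc(O)c2ccc(=O)oc2c1)CC/C=C(\C)C[C@H]1OC(C)(C)O[C@@H]1C(C)(C)O | intermediate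
12 | 5-hydroxy-7-{[(2E,6E,9R,10S)-9,10,11-trihydroxy-3,7,11-trimethyldodeca-2,6-dien-1-yl]oxy}-2H-chromen-2-one | C/C(=C\COc1cc(O)c2ccc(=O)oc2c1)CC/C=C(\C)C[C@@H](O)[C@H](O)C(C)(C)O | target

**Step count**
Total steps: 7. Longest linear sequence: 6 steps (3 → 4 → 6 → 7 → 9 → 11 → 12).

**Steps most likely to fail**

Step 5 (the proposed new method). The risks are slow oxidation of the ion-paired carboxylate, competing reversible ionisation of the C1 acetate by zerovalent palladium (it is the poorer leaving group and its ionisation is degenerate), branched or Z coupling, and an insufficient trans:cis ratio at C9. The fallback uses known chemistry, sets out from acid 6 and alcohol 2, and comes back at acetate 8. Acid 6 is reduced with BH3·SMe2 to 2-[(4S,5R)-5-(hydroxymethyl)-2,2-dimethyl-1,3-dioxolan-4-yl]propan-2-ol F1. This is oxidised (SO3·pyridine, DMSO, iPr2NEt) to (4S,5S)-5-(2-hydroxypropan-2-yl)-2,2-dimethyl-1,3-dioxolane-4-carbaldehyde F2. Hantzsch condensation with ethyl acetoacetate and ethyl 3-aminocrotonate gives diethyl 4-[(4R,5S)-5-(2-hydroxypropan-2-yl)-2,2-dimethyl-1,3-dioxolan-4-yl]-2,6-dimethyl-1,4-dihydropyridine-3,5-dicarboxylate F3. Alcohol 2 is converted with methyl chloroformate and pyridine into (2E,6E)-8-(acetyloxy)-2,6-dimethylocta-2,6-dien-1-yl methyl carbonate F4. F3 and F4 are joined by the established nickel/photoredox radical allylation of 4-alkyl-1,4-dihydropyridines with allylic carbonates (NiCl2·glyme, 4,4'-di-tert-butyl-2,2'-bipyridine, 4CzIPN, blue LEDs). The same dioxolanyl radical is again trapped anti to the carbinol substituent, giving acetate 8, which is methanolysed to 9 as in step 5.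

Step 6 (regioselective mono-etherification of a diphenol). Alkylation at the 5-OH or dialkylation would erode the yield. The fallback sets out from alcohol 9 and comes back at 11, and removes the regiochemical question by building the lactone on a symmetric arene. Mitsunobu reaction of 9 with commercial 2,4,6-trihydroxybenzaldehyde engages the only non-hydrogen-bonded 4-OH and gives 2,6-dihydroxy-4-({(2E,6E)-8-[(4R,5S)-5-(2-hydroxypropan-2-yl)-2,2-dimethyl-1,3-dioxolan-4-yl]-3,7-dimethylocta-2,6-dien-1-yl}oxy)benzaldehyde F5. Wittig reaction with Ph3P=CHCO2Et (toluene, 60 °C) gives ethyl (2E)-3-[2,6-dihydroxy-4-({(2E,6E)-8-[(4R,5S)-5-(2-hydroxypropan-2-yl)-2,2-dimethyl-1,3-dioxolan-4-yl]-3,7-dimethylocta-2,6-dien-1-yl}oxy)phenyl]prop-2-enoate F6. Irradiation at 365 nm in MeCN isomerises the cinnamate to the Z form, which lactonises onto either of the two equivalent phenols to give 11.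

Step 7 (acid hydrolysis next to an ionisable aryl allyl ether and trisubstituted olefins). Ether cleavage or cyclisation of a hydroxyl onto the 6,7-olefin could compete with slow opening of the trans-dioxolane. The fallback sets out from alcohol 9 and comes back at target 12, moving the acid step ahead of ether formation. Alcohol 9 is hydrolysed (AcOH/H2O) to (2E,6E,9R,10S)-3,7,11-trimethyldodeca-2,6-diene-1,9,10,11-tetrol F7. The allylic hydroxyl alone is converted by Corey–Kim chlorination (NCS, Me2S, CH2Cl2, −20 °C) into (3S,4R,6E,10E)-12-chloro-2,6,10-trimethyldodeca-6,10-diene-2,3,4-triol F8. F8 then alkylates 5,7-dihydroxycoumarin 10 at the 7-OH (K2CO3, acetone, rt) to give 12 directly, with no acid after the ether is in place.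

**Further compounds**
F1 | step 5 | 2-[(4S,5R)-5-(hydroxymethyl)-2,2-dimethyl-1,3-dioxolan-4-yl]propan-2-ol | OC[C@H]1OC(C)(C)O[C@@H]1C(C)(C)O
F2 | step 5 | (4S,5S)-5-(2-hydroxypropan-2-yl)-2,2-dimethyl-1,3-dioxolane-4-carbaldehyde | O=C[C@H]1OC(C)(C)O[C@@H]1C(C)(C)O
F3 | step 5 | diethyl 4-[(4R,5S)-5-(2-hydroxypropan-2-yl)-2,2-dimethyl-1,3-dioxolan-4-yl]-2,6-dimethyl-1,4-dihydropyridine-3,5-dicarboxylate | CCOC(=O)C1=C(C)NC(C)=C(C(=O)OCC)C1[C@H]1OC(C)(C)O[C@@H]1C(C)(C)O
F4 | step 5 | (2E,6E)-8-(acetyloxy)-2,6-dimethylocta-2,6-dien-1-yl methyl carbonate | C/C(=C\COC(C)=O)CC/C=C(\C)COC(=O)OC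
F5 | step 6 | 2,6-dihydroxy-4-({(2E,6E)-8-[(4R,5S)-5-(2-hydroxypropan-2-yl)-2,2-dimethyl-1,3-dioxolan-4-yl]-3,7-dimethylocta-2,6-dien-1-yl}oxy)benzaldehyde | C/C(=C\COc1cc(O)c(C=O)c(O)c1)CC/C=C(\C)C[C@H]1OC(C)(C)O[C@@H]1C(C)(C)O
F6 | step 6 | ethyl (2E)-3-[2,6-dihydroxy-4-({(2E,6E)-8-[(4R,5S)-5-(2-hydroxypropan-2-yl)-2,2-dimethyl-1,3-dioxolan-4-yl]-3,7-dimethylocta-2,6-dien-1-yl}oxy)phenyl]prop-2-enoate | C/C(=C\COc1cc(O)c(/C=C/C(=O)OCC)c(O)c1)CC/C=C(\C)C[C@H]1OC(C)(C)O[C@@H]1C(C)(C)O
F7 | step 7 | (2E,6E,9R,10S)-3,7,11-trimethyldodeca-2,6-diene-1,9,10,11-tetrol | C/C(=C\CO)CC/C=C(\C)C[C@@H](O)[C@H](O)C(C)(C)O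
F8 | step 7 | (3S,4R,6E,10E)-12-chloro-2,6,10-trimethyldodeca-6,10-diene-2,3,4-triol | C/C(=C\CCl)CC/C=C(\C)C[C@@H](O)[C@H](O)C(C)(C)O
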